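**The problem**

The target 30 is a nonaphenolic stilbene trimer in which two trans-2,3-diaryl-2,3-dihydrobenzofurans are joined by a single bond from the sp3 carbon C2 to the aromatic carbon C7'. Ring system 1 is benzo ring B fused to dihydrofuran ring C (plain locants), and ring system 2 is benzo ring E fused to dihydrofuran ring F (primed locants). Ring B carries an (E)-4-hydroxystyryl group (ring A) at C4, next to the 3,5-dihydroxyphenyl ring D on C3; ring F carries the 2,4-dihydroxyphenyl ring G on C2' and the 3,5-dihydroxyphenyl ring H on C3'. The four stereocentres (2S, 3S, 2'S, 3'S) form two vicinal pairs. Within a pair trans is the stable arrangement, so one fixed centre can govern its neighbour, but the pairs are held apart by the flat ring E and each needs its own source of absolute configuration. Nine phenols must stay masked to the last step, and the stilbene double bond will not survive trivalent iodine, carbon radicals or hydrogenation, so it must enter late. The benzylic ether bonds O1–C2 and, above all, O1'–C2' (beside the electron-rich ring G) ionise under acid. The opening for the key step is ring C itself: O1, C2, C3, C3a and C7a are the pyranone ring of a flavanone less its carbonyl carbon, with O1, C2 and the aryl group on C2 already in flavanone positions. A shift of the ring B carbon from the carbonyl carbon to the neighbouring CH2 therefore turns a 2-arylchroman-4-one into ring C and leaves the expelled carbon as a carboxyl group on C3, exactly where ring D has to be attached.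

**Retrosynthesis**

The nine O–H bonds of 30 are traced back to the O–CH3 bonds of nonamethyl ether 29. Methyl is preferred to benzyl or silyl because every aromatic building block is sold as its methyl ether and because methyl ethers are indifferent to the organolithium, carbene, trivalent iodine, radical and palladium steps. Hydrogenolysis of benzyl ethers would also reduce the stilbene. The forward reaction must cleave all nine ethers in one operation, leave the alkene E, and let rings C and F reclose trans if they open.

In 29 the bond between C4 and the styryl carbon is cut (Suzuki–Miyaura coupling), giving aryl chloride 27 and the commercial (E)-styrylboronic acid 28. The neighbouring cut through the double bond would need a C4 aldehyde and would leave the E/Z ratio to an olefination. The chosen cut brings the alkene in with fixed geometry after every step that would destroy it. Chlorine is the marker at C4 because it is inert to divalent palladium, trivalent iodine and nickel at room temperature, yet couples with a dialkylbiarylphosphine ligand.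

The C3–ring D bond of 27 is cut next: decarboxylative arylation of the N-acyloxyphthalimide 24 with arylzinc reagent 26, which is made from bromide 5 through aryllithium 25; 24 comes from acid 23 and 23 from methyl ester 22. Building ring C with ring D already in place would require both ring C centres to be created at once beside the bulky ring system 2. This cut instead leaves an ester on C3, the natural product of a ring contraction, and lets C2 decide C3 in the radical step. The forward reaction must leave C4–Cl alone.

Ester 22 is the retron of the oxidative ring contraction of a flavanone. The C3–C3a bond is cut and C3a is reconnected to the ester carbon, which becomes the carbonyl carbon C4 of flavanone 20. This reduces the stereochemical problem of ring C to the single centre C2 of 20, since C3 of 22 follows from C2. It also exchanges a ring that is hard to close with control for a six-membered ring made by carbonyl chemistry. The forward reaction must move the fused-ring bond and not the C2 aryl group, and must not open the O1–C2 bond.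

Flavanone 20 is cut at C2–C7', the bond that joins the two halves, giving chromone 19 and boronic acid 14 (asymmetric conjugate addition with Pd(OCOCF3)2 and a chiral pyridine-oxazoline). The alternative cut at O1–C2 (oxa-Michael closure of a 2'-hydroxychalcone) is held in reserve, because it has no reliable catalyst control. The precursors are an achiral bicyclic enone and a boronic acid that already carries both ring F centres. The reaction must set C2 by the catalyst, against whatever bias ring F exerts.

Chromone 19 is cut at O1–C2 and C2–C3 to 2'-hydroxyacetophenone 17 and a one-carbon unit (through enaminone 18). Ketone 17 goes back to dimethyl ether 16 (chelation-controlled demethylation) and 16 to 1-chloro-3,5-dimethoxybenzene 15 (Friedel–Crafts acylation).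

Boronic acid 14 comes from bromide 12 through aryllithium 13. In 12 the C2'–C3' bond is cut: the carbene from diaryldiazomethane 10 inserts into the benzylic O–CH2 bond of its 2,4-dimethoxybenzyl ether, and acid turns the cis product 11 into trans 12. Among closures of ring F this one creates C3' under catalyst control and tolerates the aryl bromide. The electron-rich ring G, a liability elsewhere, here speeds both insertion and isomerisation. Diazo compound 10 comes from hydrazone 9 and this from ketone 8.

Ketone 8 is cut at the carbonyl–ring H bond to aldehyde 4 and Grignard reagent 6 (from bromide 5), by way of carbinol 7. Aldehyde 4 is cut at the benzylic C–O bond to salicylaldehyde 2 and alcohol 3 (Mitsunobu), and 2 goes back to 2-bromo-5-methoxyphenol 1 by ortho-formylation. The bromine of 1 already stands ortho to OH and para to OMe, so the C7' marker never has to be introduced by a selective halogenation.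

**Roads not taken**

Alternative 1: The cuts are C2–C3 and O1–C2 of ring C, a [4+1] annulation in which C2 is the one-carbon unit. Sulfone A2 (a ring B phenol with ring D and a sulfonyl group on the ortho benzylic carbon) and the benzylic sulfonium salt A3 of ring system 2 are treated with Cs2CO3. A2 loses sulfinate to give an ortho-quinone methide and A3 gives its ylide. The ylide carbon adds to the methide carbon and the phenoxide displaces the sulfide, giving the C4 bromide A1.
- Merits: ring C, both its stereocentres and ring D arrive in one convergent step; the C4 bromide would couple more easily than chloride 27; no trivalent iodine touches the electron-rich rings; and from 12 the main line is one or two steps shorter.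
- Weak points: the quinone methide is flat and achiral, the stereocentres of the ylide are remote, and no chiral catalyst takes part. Trans is expected, but the (2S,3S) and (2R,3R) forms of ring C should arise without useful preference and differ only in the mutual orientation of two distant halves. The semi-stabilised ylide is flanked by the ring F oxygen, and A2 needs its benzylic carbon at the ring B position between OH and Br, the most crowded of three open sites.
- Comparison: this road is shorter and more convergent. The chosen plan sets control against that: C2 is fixed by a chiral catalyst in step 11 and C3 follows from C2, so no material is lost to a diastereomer that cannot be corrected.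

Alternative 2: The cut is C2'–C3' of ring F. Diaryldiazomethane 10 is decomposed by Rh2(S-PTAD)4 (or its enantiomer). The dirhodium carbene inserts into a hydrogen of the O–CH2 group and closes ring F as the cis isomer 11. CF3CO2H added to the same flask gives the trans bromide A4, which is compound 12.
- Merits: the ring and the C3' configuration are made in one catalytic operation, C2' follows by equilibration, the aryl bromide is tolerated, and the reaction has direct precedent on resveratrol-type diaryl systems.
- Relation to the chosen plan: for ring F nothing better is available, and the chosen plan uses exactly this reaction as its step 6. On that ground the chosen plan has nothing to set against it.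
- What is not taken is its use as the centre of the whole plan. Carried through, it would close ring C by a second insertion from diazo compound A5 (the ring B diaryldiazomethane etherified with the C7'–CH2 group of ring system 2). That would give 27 with ring D already in place and would probably be shorter.
- Weak points of that extension: the ketone behind A5 is flanked by chlorine and a bulky ether and must be condensed with hydrazine on advanced material; the methylene group to be attacked sits beside ring E; the catalyst must override a hindered chiral substrate; and the acid needed to move ring C from cis to trans also opens ring F.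
- The chosen plan instead joins two separately made halves by a catalytic C–C bond formation and takes C3 from C2 in a radical step that needs no isomerisation. It pays for this with three functional-group steps.

Alternative 3: The cut is the aryl ether bond O1'–C7a' of ring F. The stereodefined triarylethanol A7, whose third aryl group is 2-fluoro-6-methoxyphenyl, is treated with lithium 2,2,6,6-tetramethylpiperidide. Deprotonation ortho to fluorine and loss of LiF give an aryne across C7'–C7a'. The lithium alkoxide on C2' adds to C7a' and closes ring F, and iodine quenches the aryllithium left at C7' to give iodide A6.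
- Merits: ring closure and the C7' handle come in one operation with full regiocontrol and no transition metal, and an iodide would be borylated more easily than bromide 12.
- Weak points: the stereochemical problem is only moved into the open chain. A7 has two adjacent centres, a labile 2,4-dimethoxybenzylic carbinol and a diarylmethine, with no simple catalytic asymmetric entry, and the obvious ketone precursor would racemise at the diarylmethine. The amide base also meets C–H bonds at least as acidic as the one beside fluorine (between the two methoxy groups of rings G and H, and the doubly benzylic C3'–H), so the site of metalation and the integrity of C3' are in doubt.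
- Comparison: from A7 this road is as short as the insertion route and its halide is the better one. The chosen plan sets against it a ring F configuration that comes from a catalytic step with close precedent. Like Alternative 2 it leaves ring C open, for which the ring contraction would still be needed.

Key step: step 12

**Route**

In the names below, "RS2" stands for the (2S,3S)-2-(2,4-dimethoxyphenyl)-3-(3,5-dimethoxyphenyl)-4-methoxy-2,3-dihydro-1-benzofuran-7-yl group (ring system 2 as its methyl ethers, attached through C7').

Assumption: the sense of induction of Rh2(S-PTAD)4 in step 6 and of the (R)-pyridine-oxazoline in step 11 is assigned by analogy with the parent benzyl ether and chromone cases; if a model run shows the opposite sense, the mirror-image catalyst is used and nothing else changes.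

Step 1
Reactants: 1 2-bromo-5-methoxyphenol
Product: 2 3-bromo-2-hydroxy-6-methoxybenzaldehyde
Conditions: MgCl2, Et3N, (CH2O)n, MeCN, reflux
Reagents that add atoms: formaldehyde (as paraformaldehyde), C=O
Why: Magnesium phenoxide-directed ortho-formylation (Casnati–Skattebøl reaction) delivers formaldehyde only ortho to the phenol oxygen; C2 is blocked by bromine, so the aldehyde can only enter at C6 between OH and OMe, the future C3a'.

Step 2
Reactants: 2 3-bromo-2-hydroxy-6-methoxybenzaldehyde; 3 (2,4-dimethoxyphenyl)methanol
Product: 4 3-bromo-2-[(2,4-dimethoxyphenyl)methoxy]-6-methoxybenzaldehyde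
Conditions: PPh3, iPrO2C–N=N–CO2iPr, THF, 0 °C to rt
Reagents that add atoms: none
Why: Mitsunobu etherification: the acidic, hydrogen-bonded salicylaldehyde phenol is alkylated by the activated primary benzylic alcohol under neutral conditions, which avoids the unstable 2,4-dimethoxybenzyl halides.

Step 3
Reactants: 4 3-bromo-2-[(2,4-dimethoxyphenyl)methoxy]-6-methoxybenzaldehyde; 5 1-bromo-3,5-dimethoxybenzene
Product: 7 rac-{3-bromo-2-[(2,4-dimethoxyphenyl)methoxy]-6-methoxyphenyl}(3,5-dimethoxyphenyl)methanol, via (3,5-dimethoxyphenyl)magnesium bromide 6 (not isolated)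
Conditions: 5, Mg, THF, 40 °C; then 4, THF, −20 to 0 °C; then H2O
Reagents that add atoms: none
Why: Addition of an aryl Grignard reagent to an aldehyde; at or below 0 °C the aryl bromide and the ethers are inert. The carbinol centre is racemic and is erased in the next step.

Step 4
Reactants: 7 rac-{3-bromo-2-[(2,4-dimethoxyphenyl)methoxy]-6-methoxyphenyl}(3,5-dimethoxyphenyl)methanol
Product: 8 {3-bromo-2-[(2,4-dimethoxyphenyl)methoxy]-6-methoxyphenyl}(3,5-dimethoxyphenyl)methanone
Conditions: Dess–Martin periodinane, NaHCO3, CH2Cl2, rt
Reagents that add atoms: none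
Why: Dess–Martin oxidation of a diaryl carbinol to the benzophenone under buffered, non-acidic conditions that spare the acid-labile benzyl ether.

Step 5
Reactants: 8 {3-bromo-2-[(2,4-dimethoxyphenyl)methoxy]-6-methoxyphenyl}(3,5-dimethoxyphenyl)methanone
Product: 9 {3-bromo-2-[(2,4-dimethoxyphenyl)methoxy]-6-methoxyphenyl}(3,5-dimethoxyphenyl)methanone hydrazone (E/Z mixture)
Conditions: N2H4·H2O (excess), EtOH, 100 °C (sealed tube)
Reagents that add atoms: hydrazine (as hydrate), NN
Why: Condensation of the ketone with hydrazine gives the N-unsubstituted hydrazone, the precursor of the diazo compound; excess hydrazine and heat are needed because both ortho positions of one aryl group are substituted.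

Step 6
Reactants: 9 {3-bromo-2-[(2,4-dimethoxyphenyl)methoxy]-6-methoxyphenyl}(3,5-dimethoxyphenyl)methanone hydrazone
Product: 12 (2S,3S)-7-bromo-2-(2,4-dimethoxyphenyl)-3-(3,5-dimethoxyphenyl)-4-methoxy-2,3-dihydro-1-benzofuran, via the diaryldiazomethane 10 (not isolated), via the cis-(2R,3S) dihydrobenzofuran 11 (not isolated)
Conditions: MnO2, CH2Cl2, 0 °C, filter; Rh2(S-PTAD)4 (1 mol%), CH2Cl2, −20 °C to rt; then CF3CO2H, 0 °C
Reagents that add atoms: none
Why: MnO2 dehydrogenates the hydrazone to the diaryldiazomethane, whose dirhodium carbene inserts into the hydridic benzylic C–H bond of the ether (intramolecular donor/donor carbene C–H insertion), closing ring F cis with C3' set by the chiral carboxylate ligands. Trifluoroacetic acid then ionises the O1'–C2' bond, made labile by ring G, and reclosure gives the thermodynamic trans isomer with C3' untouched, so C2' is set by C3'.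

Step 7
Reactants: 12 (2S,3S)-7-bromo-2-(2,4-dimethoxyphenyl)-3-(3,5-dimethoxyphenyl)-4-methoxy-2,3-dihydro-1-benzofuran
Product: 14 [(2S,3S)-2-(2,4-dimethoxyphenyl)-3-(3,5-dimethoxyphenyl)-4-methoxy-2,3-dihydro-1-benzofuran-7-yl]boronic acid (RS2-boronic acid), via the C7' aryllithium 13 (not isolated)
Conditions: n-BuLi, THF, −78 °C; B(OiPr)3, −78 °C to rt; 0.5 M HCl, 0 °C
Reagents that add atoms: triisopropyl borate, CC(C)OB(OC(C)C)OC(C)C; water, O
Why: Bromine–lithium exchange at −78 °C is faster than any deprotonation, and the aryllithium is trapped by the borate; brief cold hydrolysis gives the boronic acid (lithiation–borylation) without disturbing ring F.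

Step 8
Reactants: 15 1-chloro-3,5-dimethoxybenzene
Product: 16 1-(2-chloro-4,6-dimethoxyphenyl)ethan-1-one
Conditions: AcCl, AlCl3, CH2Cl2, 0 °C to rt
Reagents that add atoms: acetyl chloride, CC(=O)Cl
Why: Friedel–Crafts acylation; the position para to one methoxy group and ortho to the other is favoured over the position between the two methoxy groups, as with other 5-substituted resorcinol dimethyl ethers.

Step 9
Reactants: 16 1-(2-chloro-4,6-dimethoxyphenyl)ethan-1-one
Product: 17 1-(2-chloro-6-hydroxy-4-methoxyphenyl)ethan-1-one
Conditions: BCl3, CH2Cl2, −78 to 0 °C; then H2O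
Reagents that add atoms: none
Why: BCl3 binds the ketone and removes only the methyl group of the ortho methoxy group through a six-membered chelate (chelation-controlled demethylation); the para methoxy group stays.

Step 10
Reactants: 17 1-(2-chloro-6-hydroxy-4-methoxyphenyl)ethan-1-one
Product: 19 5-chloro-7-methoxy-4H-chromen-4-one, via the (E)-enaminone 18 (not isolated)
Conditions: Me2NCH(OMe)2, toluene, 100 °C; then conc. HCl, CH2Cl2, rt
Reagents that add atoms: N,N-dimethylformamide dimethyl acetal, COC(OC)N(C)C
Why: Condensation of the methyl ketone with the formamide acetal gives the enaminone; acid then triggers conjugate addition of the phenol and loss of dimethylamine to close the chromone (enaminone route to chromones).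

Step 11
Reactants: 19 5-chloro-7-methoxy-4H-chromen-4-one; 14 [(2S,3S)-2-(2,4-dimethoxyphenyl)-3-(3,5-dimethoxyphenyl)-4-methoxy-2,3-dihydro-1-benzofuran-7-yl]boronic acid (RS2-boronic acid)
Product: 20 (2S)-5-chloro-7-methoxy-2-RS2-2,3-dihydro-4H-chromen-4-one
Conditions: Pd(OCOCF3)2 (10 mol%), (R)-4-tert-butyl-2-(pyridin-2-yl)-4,5-dihydro-1,3-oxazole (12 mol%), NH4PF6 (30 mol%), H2O (5 equiv), ClCH2CH2Cl, 60 °C
Reagents that add atoms: none
Why: Palladium-catalysed asymmetric conjugate addition of an arylboronic acid to a chromone: the cationic aryl–palladium pyridine-oxazoline complex inserts the C2=C3 bond on one face and protonolysis releases the flavanone, so C2 is set by the ligand, the remote ring F centres being expected to have little say. The chloride is untouched because the cycle stays at divalent palladium.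

Step 12
Reactants: 20 (2S)-5-chloro-7-methoxy-2-RS2-2,3-dihydro-4H-chromen-4-one
Product: 22 methyl (2S,3S)-4-chloro-6-methoxy-2-RS2-2,3-dihydro-1-benzofuran-3-carboxylate (trans), via the methyl enol ether 21 (not isolated)
Conditions: HC(OMe)3 (solvent), H2SO4 (cat.), 0 °C; then PhI(OAc)2 (1.1 equiv), 0 °C to rt
Reagents that add atoms: trimethyl orthoformate, COC(OC)OC
Why: In trimethyl orthoformate the acid converts the ketone into its dimethyl ketal and methyl enol ether 21; PhI(OAc)2, activated by the acid, attacks C3 of 21 on the face away from the C2 aryl group, and methanol closes the oxocarbenium ion to a C3-iodanyl 4,4-dimethoxychroman. The equatorial C3–I bond is antiperiplanar to the C4–C4a ring bond, so the electron-rich ring B carbon C4a (para to OMe, ortho to O1) shifts from C4 to C3 through a bridged phenonium ion as iodobenzene leaves, and the dimethoxycarbenium ion at the old C4 is demethylated by acetate to the methyl ester. The closest known reaction type is the oxidative 1,2-aryl shift of aryl ketone ketals with trivalent iodine or trivalent thallium, in its ring-contracting form on flavanones. Ring C is therefore closed not by cyclisation but by contraction of the six-membered pyranone: the C3–C3a bond forms by intramolecular backside displacement at C3 (a 3-exo-tet attack of the arene, then opening of the phenonium ion at C4). C2 is not a reacting centre and keeps its S configuration; C3 is set by it, since iodane and migrating carbon add anti and the inversion at C3 places the ester trans to the C2 aryl group, which is also the stable arrangement of this epimerisable ester. The selectivity needed is migration of the fused-ring bond instead of the C2 aryl group (isoflavone pathway) or loss of H2 (flavone pathway): the aryl group is held equatorial by its ortho substituent and by the 1,3-diaxial clash an axial aryl would have with a ketal methoxy group, so it cannot become antiperiplanar to C3–I, while the ring bond is, and only its shift ends in a doubly oxygen-stabilised cation. Acid is kept catalytic and the oxidant near one equivalent so that rings G and H and the benzylic ether of ring F are exposed as briefly as possible.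

Step 13
Reactants: 22 methyl (2S,3S)-4-chloro-6-methoxy-2-RS2-2,3-dihydro-1-benzofuran-3-carboxylate
Product: 23 (2S,3S)-4-chloro-6-methoxy-2-RS2-2,3-dihydro-1-benzofuran-3-carboxylic acid
Conditions: Me3SnOH, ClCH2CH2Cl, 80 °C; then 0.5 M HCl wash
Reagents that add atoms: trimethyltin hydroxide, C[Sn](C)(C)O
Why: Me3SnOH cleaves the methyl ester under neutral conditions; aqueous hydroxide is avoided because the C3 enolate could expel the O1 phenoxide by E1cB ring opening. Epimerisation at C3 would not matter, since this centre becomes a radical in step 15.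

Step 14
Reactants: 23 (2S,3S)-4-chloro-6-methoxy-2-RS2-2,3-dihydro-1-benzofuran-3-carboxylic acid
Product: 24 1,3-dioxoisoindolin-2-yl (2S,3S)-4-chloro-6-methoxy-2-RS2-2,3-dihydro-1-benzofuran-3-carboxylate
Conditions: N-hydroxyphthalimide, iPrN=C=NiPr, DMAP (cat.), CH2Cl2, rt
Reagents that add atoms: N-hydroxyphthalimide, O=C1N(O)C(=O)c2ccccc12
Why: Carbodiimide esterification (Steglich type) with N-hydroxyphthalimide gives the redox-active ester under mild, nearly neutral conditions.

Step 15
Reactants: 24 1,3-dioxoisoindolin-2-yl (2S,3S)-4-chloro-6-methoxy-2-RS2-2,3-dihydro-1-benzofuran-3-carboxylate; 5 1-bromo-3,5-dimethoxybenzene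
Product: 27 (2S,3S)-4-chloro-3-(3,5-dimethoxyphenyl)-6-methoxy-2-RS2-2,3-dihydro-1-benzofuran, via (3,5-dimethoxyphenyl)lithium 25 (not isolated), via (3,5-dimethoxyphenyl)zinc chloride 26 (not isolated)
Conditions: 5, t-BuLi (2 equiv), THF, −78 °C; ZnCl2, THF, −78 °C to rt; then 24, NiCl2(dme) (20 mol%), 4,4'-di-tert-butyl-2,2'-bipyridine (40 mol%), THF/DMF, rt
Reagents that add atoms: none
Why: Bromine–lithium exchange with tert-butyllithium (the second equivalent destroys the tert-butyl bromide, so no alkyl halide is left to compete at nickel) gives aryllithium 25, ZnCl2 transmetalates it to arylzinc 26, and 26 enters the nickel-catalysed decarboxylative arylation of the redox-active ester (Negishi type): electron transfer from low-valent nickel fragments 24 to CO2, phthalimide anion and the benzylic C3 radical, which the aryl–nickel species captures before reductive elimination. The planar radical is arylated on the face away from the C2 aryl group, so C3 is set trans by C2; at rt the hindered, electron-rich C4–Cl bond should not undergo oxidative addition.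

Step 16
Reactants: 27 (2S,3S)-4-chloro-3-(3,5-dimethoxyphenyl)-6-methoxy-2-RS2-2,3-dihydro-1-benzofuran; 28 [(E)-2-(4-methoxyphenyl)ethenyl]boronic acid
Product: 29 (2S,3S)-3-(3,5-dimethoxyphenyl)-6-methoxy-4-[(E)-2-(4-methoxyphenyl)ethenyl]-2-RS2-2,3-dihydro-1-benzofuran
Conditions: Pd(OAc)2 (5 mol%), SPhos (10 mol%), K3PO4, toluene/H2O, 100 °C
Reagents that add atoms: none
Why: Suzuki–Miyaura coupling of an aryl chloride; the electron-rich dialkylbiarylphosphine enables oxidative addition into the hindered C4–Cl bond, and the alkenylboronic acid transfers with retention of the E geometry.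

Step 17
Reactants: 29 (2S,3S)-3-(3,5-dimethoxyphenyl)-6-methoxy-4-[(E)-2-(4-methoxyphenyl)ethenyl]-2-RS2-2,3-dihydro-1-benzofuran
Product: 30 (2S,3S)-2-[(2S,3S)-2-(2,4-dihydroxyphenyl)-3-(3,5-dihydroxyphenyl)-4-hydroxy-2,3-dihydro-1-benzofuran-7-yl]-3-(3,5-dihydroxyphenyl)-4-[(E)-2-(4-hydroxyphenyl)ethenyl]-2,3-dihydro-1-benzofuran-6-ol (CNP0397447.1)
Conditions: BBr3 (excess), CH2Cl2, −78 °C to rt; then H2O, 0 °C
Reagents that add atoms: none
Why: BBr3 cleaves all nine aryl methyl ethers (Lewis acid-mediated demethylation). Any ionisation of the O1–C2 or O1'–C2' bond is corrected by reclosure trans to the fixed C3 and C3' centres.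

**Compound list**

1 | 2-bromo-5-methoxyphenol | COc1ccc(Br)c(O)c1 | starting material
2 | 3-bromo-2-hydroxy-6-methoxybenzaldehyde | O=Cc1c(O)c(Br)ccc1OC | intermediate
3 | (2,4-dimethoxyphenyl)methanol | COc1ccc(CO)c(OC)c1 | starting material
4 | 3-bromo-2-[(2,4-dimethoxyphenyl)methoxy]-6-methoxybenzaldehyde | O=Cc1c(OCc2ccc(OC)cc2OC)c(Br)ccc1OC | intermediate
5 | 1-bromo-3,5-dimethoxybenzene | COc1cc(Br)cc(OC)c1 | starting material
6 | (3,5-dimethoxyphenyl)magnesium bromide | COc1cc([Mg]Br)cc(OC)c1 | intermediate
7 | rac-{3-bromo-2-[(2,4-dimethoxyphenyl)methoxy]-6-methoxyphenyl}(3,5-dimethoxyphenyl)methanol | COc1cc(OC)cc(c1)C(O)c1c(OCc2ccc(OC)cc2OC)c(Br)ccc1OC | intermediate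
8 | {3-bromo-2-[(2,4-dimethoxyphenyl)methoxy]-6-methoxyphenyl}(3,5-dimethoxyphenyl)methanone | COc1cc(OC)cc(c1)C(=O)c1c(OCc2ccc(OC)cc2OC)c(Br)ccc1OC | intermediate
9 | {3-bromo-2-[(2,4-dimethoxyphenyl)methoxy]-6-methoxyphenyl}(3,5-dimethoxyphenyl)methanone hydrazone (E/Z mixture) | NN=C(c1cc(OC)cc(OC)c1)c1c(OCc2ccc(OC)cc2OC)c(Br)ccc1OC | intermediate
10 | 1-bromo-3-[diazo(3,5-dimethoxyphenyl)methyl]-2-[(2,4-dimethoxyphenyl)methoxy]-4-methoxybenzene | [N-]=[N+]=C(c1cc(OC)cc(OC)c1)c1c(OCc2ccc(OC)cc2OC)c(Br)ccc1OC | intermediate
11 | (2R,3S)-7-bromo-2-(2,4-dimethoxyphenyl)-3-(3,5-dimethoxyphenyl)-4-methoxy-2,3-dihydro-1-benzofuran (cis) | Brc1ccc(OC)c2c1O[C@@H](c1ccc(OC)cc1OC)[C@H]2c1cc(OC)cc(OC)c1 | intermediate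
12 | (2S,3S)-7-bromo-2-(2,4-dimethoxyphenyl)-3-(3,5-dimethoxyphenyl)-4-methoxy-2,3-dihydro-1-benzofuran (trans) | Brc1ccc(OC)c2c1O[C@H](c1ccc(OC)cc1OC)[C@H]2c1cc(OC)cc(OC)c1 | intermediate
13 | [(2S,3S)-2-(2,4-dimethoxyphenyl)-3-(3,5-dimethoxyphenyl)-4-methoxy-2,3-dihydro-1-benzofuran-7-yl]lithium | [Li]c1ccc(OC)c2c1O[C@H](c1ccc(OC)cc1OC)[C@H]2c1cc(OC)cc(OC)c1 | intermediate
14 | [(2S,3S)-2-(2,4-dimethoxyphenyl)-3-(3,5-dimethoxyphenyl)-4-methoxy-2,3-dihydro-1-benzofuran-7-yl]boronic acid | OB(O)c1ccc(OC)c2c1O[C@H](c1ccc(OC)cc1OC)[C@H]2c1cc(OC)cc(OC)c1 | intermediate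
15 | 1-chloro-3,5-dimethoxybenzene | COc1cc(Cl)cc(OC)c1 | starting material
16 | 1-(2-chloro-4,6-dimethoxyphenyl)ethan-1-one | CC(=O)c1c(Cl)cc(OC)cc1OC | intermediate
17 | 1-(2-chloro-6-hydroxy-4-methoxyphenyl)ethan-1-one | CC(=O)c1c(Cl)cc(OC)cc1O | intermediate
18 | (E)-1-(2-chloro-6-hydroxy-4-methoxyphenyl)-3-(dimethylamino)prop-2-en-1-one | CN(C)/C=C/C(=O)c1c(Cl)cc(OC)cc1O | intermediate
19 | 5-chloro-7-methoxy-4H-chromen-4-one | O=c1ccoc2cc(OC)cc(Cl)c12 | intermediate
20 | (2S)-5-chloro-7-methoxy-2-RS2-2,3-dihydro-4H-chromen-4-one | O=C1C[C@@H](c2ccc(OC)c3c2O[C@H](c2ccc(OC)cc2OC)[C@H]3c2cc(OC)cc(OC)c2)Oc2cc(OC)cc(Cl)c21 | intermediate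
21 | (2S)-5-chloro-4,7-dimethoxy-2-RS2-2H-chromene | COC1=C[C@@H](c2ccc(OC)c3c2O[C@H](c2ccc(OC)cc2OC)[C@H]3c2cc(OC)cc(OC)c2)Oc2cc(OC)cc(Cl)c21 | intermediate
22 | methyl (2S,3S)-4-chloro-6-methoxy-2-RS2-2,3-dihydro-1-benzofuran-3-carboxylate | Clc1cc(OC)cc2c1[C@H](C(=O)OC)[C@@H](c1ccc(OC)c3c1O[C@H](c1ccc(OC)cc1OC)[C@H]3c1cc(OC)cc(OC)c1)O2 | intermediate
23 | (2S,3S)-4-chloro-6-methoxy-2-RS2-2,3-dihydro-1-benzofuran-3-carboxylic acid | Clc1cc(OC)cc2c1[C@H](C(=O)O)[C@@H](c1ccc(OC)c3c1O[C@H](c1ccc(OC)cc1OC)[C@H]3c1cc(OC)cc(OC)c1)O2 | intermediate
24 | 1,3-dioxoisoindolin-2-yl (2S,3S)-4-chloro-6-methoxy-2-RS2-2,3-dihydro-1-benzofuran-3-carboxylate | Clc1cc(OC)cc2c1[C@H](C(=O)ON1C(=O)c3ccccc3C1=O)[C@@H](c1ccc(OC)c3c1O[C@H](c1ccc(OC)cc1OC)[C@H]3c1cc(OC)cc(OC)c1)O2 | intermediate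
25 | (3,5-dimethoxyphenyl)lithium | [Li]c1cc(OC)cc(OC)c1 | intermediate
26 | (3,5-dimethoxyphenyl)zinc chloride | COc1cc([Zn]Cl)cc(OC)c1 | intermediate
27 | (2S,3S)-4-chloro-3-(3,5-dimethoxyphenyl)-6-methoxy-2-RS2-2,3-dihydro-1-benzofuran | Clc1cc(OC)cc2c1[C@H](c1cc(OC)cc(OC)c1)[C@@H](c1ccc(OC)c3c1O[C@H](c1ccc(OC)cc1OC)[C@H]3c1cc(OC)cc(OC)c1)O2 | intermediate
28 | [(E)-2-(4-methoxyphenyl)ethenyl]boronic acid | COc1ccc(/C=C/B(O)O)cc1 | starting material
29 | (2S,3S)-3-(3,5-dimethoxyphenyl)-6-methoxy-4-[(E)-2-(4-methoxyphenyl)ethenyl]-2-RS2-2,3-dihydro-1-benzofuran | COc1ccc(/C=C/c2cc(OC)cc3c2[C@H](c2cc(OC)cc(OC)c2)[C@@H](c2ccc(OC)c4c2O[C@H](c2ccc(OC)cc2OC)[C@H]4c2cc(OC)cc(OC)c2)O3)cc1 | intermediate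
30 | (2S,3S)-2-[(2S,3S)-2-(2,4-dihydroxyphenyl)-3-(3,5-dihydroxyphenyl)-4-hydroxy-2,3-dihydro-1-benzofuran-7-yl]-3-(3,5-dihydroxyphenyl)-4-[(E)-2-(4-hydroxyphenyl)ethenyl]-2,3-dihydro-1-benzofuran-6-ol | Oc1ccc(/C=C/c2cc(O)cc3c2[C@H](c2cc(O)cc(O)c2)[C@@H](c2ccc(O)c4c2O[C@H](c2ccc(O)cc2O)[C@H]4c2cc(O)cc(O)c2)O3)cc1 | target

**Step count and risks**

Total: 17 steps. Longest linear sequence: 14 steps (steps 1–7 and 11–17, from 1); the chromone branch (steps 8–10) joins at step 11.

Step 12 (key step). Ketalisation of the carbonyl group may be slow beside the peri chlorine, so that the oxidant lingers and attacks the electron-rich rings G and H. The iodane may form cis to the C2 aryl group, or the ring may flip, so that the C2 aryl group migrates or H2 is lost instead of the ring bond shifting. The acid may ionise O1–C2 (epimerisation at C2 through ring opening) or O1'–C2' (a transient phenol exposed to the oxidant). Fallback, a Wolff ring contraction that forms the same bond without acid or oxidant: starting from 20, LiN(SiMe3)2 and CF3CO2CH2CF3 in THF at −78 °C give the 3-trifluoroacetyl flavanone F1. Detrifluoroacetylative diazo transfer with MsN3 and Et3N gives the 3-diazoflavanone F2. Irradiation in methanol (or PhCO2Ag, Et3N) sends F2 through the ketene to the methyl ester, formed together with the cis ester F3, and a catalytic amount of DBU equilibrates the mixture to the trans ester 22, where the route is rejoined.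

Step 11. Transmetalation of the hindered ortho-alkoxy boronic acid may be slower than its protodeboronation in the aqueous, mildly acidic medium. The chiral substrate may be mismatched with the ligand, and the product may epimerise at C2 by reversible ring opening during heating. Fallback, closing the O1–C2 bond instead of the C2–C7' bond: starting from 12, bromine–lithium exchange and DMF give the aldehyde F4. Claisen–Schmidt condensation with 17 (KOH, EtOH) gives the 2'-hydroxychalcone F5. Oxa-Michael cyclisation (NaOAc, EtOH, reflux) gives 20 together with its C2 epimer F6. Because ring F is already enantiopure, the two are diastereomers and separable by chromatography; F6 is returned to the equilibrium, and the route is rejoined at 20.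

Step 6. With so electron-rich a benzyl group the insertion may turn stepwise (hydride transfer, then closure of the zwitterion) and lose enantioselectivity. The carbene may be lost to azine formation or to insertion into the neighbouring methoxy group, and in the acid stage the cation may eliminate instead of reclosing. Some protection is built in: step 11 is catalyst-controlled, so any minor enantiomer of ring system 2 ends up in a diastereomer of 20. Fallback, resolution in place of asymmetric induction: starting from 9, the insertion is run with achiral Rh2(OAc)4 and gives 12 together with its enantiomer, the (2R,3R) bromide F7. Steps 7 and 11 are run unchanged and give boronic acid 14 with its enantiomer F8 and, under the chiral palladium catalyst, flavanone 20 with the diastereomeric flavanone F9 that carries the (2R,3R) ring system. Chromatographic separation rejoins the route at 20.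

Step 5. Condensation at a carbonyl group with both ortho positions of one aryl group substituted may stall, and forcing it risks cleavage of the benzyl ether or Wolff–Kishner-type reduction. Fallback, transimination instead of condensation: starting from 4, I2 and aqueous NH3 in THF convert the aldehyde into the nitrile F10. Addition of Grignard reagent 6, made from 5 as in step 3 (THF, reflux, CuBr cat.), and a quench with dry methanol give the N-unsubstituted ketimine F11, and exchange with N2H4 gives hydrazone 9, where the route is rejoined.

Step 15. The benzylic radical may dimerise or be reduced before nickel captures it, zerovalent nickel may insert into the C4–Cl bond, and the facial preference at C3 may be incomplete. Fallback, carboxylate oxidation instead of ester reduction and an aryl halide instead of an arylzinc: starting from 23, dual photoredox/nickel decarboxylative arylation with bromide 5 ([Ir(dF(CF3)ppy)2(dtbbpy)]PF6, NiCl2(dme), 4,4'-di-tert-butyl-2,2'-bipyridine, Cs2CO3, DMF, blue light) gives 27, where the route is rejoined. This fallback makes no new compound (F0).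

Step 17. Ionised benzylic ethers may be intercepted (attack by a neighbouring electron-rich ring, elimination) before they reclose, HBr formed on quenching may add to or isomerise the stilbene, and cleavage of nine ethers may stop short. Fallback, nucleophilic instead of Lewis-acidic cleavage: starting from 29, NaSEt in DMF at 140 °C removes the methyl groups by SN2 attack under basic conditions, in which the benzylic ethers do not ionise, and acidification gives 30. This fallback makes no new compound (F0).

**Further compounds**

F1 | step 12 | (2S)-5-chloro-7-methoxy-2-RS2-3-(trifluoroacetyl)-2,3-dihydro-4H-chromen-4-one (C3 epimers and enol form) | O=C1C(C(=O)C(F)(F)F)[C@@H](c2ccc(OC)c3c2O[C@H](c2ccc(OC)cc2OC)[C@H]3c2cc(OC)cc(OC)c2)Oc2cc(OC)cc(Cl)c21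
F2 | step 12 | (2R)-5-chloro-3-diazo-7-methoxy-2-RS2-2,3-dihydro-4H-chromen-4-one | O=C1C(=[N+]=[N-])[C@@H](c2ccc(OC)c3c2O[C@H](c2ccc(OC)cc2OC)[C@H]3c2cc(OC)cc(OC)c2)Oc2cc(OC)cc(Cl)c21
F3 | step 12 | methyl (2S,3R)-4-chloro-6-methoxy-2-RS2-2,3-dihydro-1-benzofuran-3-carboxylate (cis) | Clc1cc(OC)cc2c1[C@@H](C(=O)OC)[C@@H](c1ccc(OC)c3c1O[C@H](c1ccc(OC)cc1OC)[C@H]3c1cc(OC)cc(OC)c1)O2
F4 | step 11 | (2S,3S)-2-(2,4-dimethoxyphenyl)-3-(3,5-dimethoxyphenyl)-4-methoxy-2,3-dihydro-1-benzofuran-7-carbaldehyde | O=Cc1ccc(OC)c2c1O[C@H](c1ccc(OC)cc1OC)[C@H]2c1cc(OC)cc(OC)c1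
F5 | step 11 | (E)-1-(2-chloro-6-hydroxy-4-methoxyphenyl)-3-RS2-prop-2-en-1-one | COc1cc(O)c(C(=O)/C=C/c2ccc(OC)c3c2O[C@H](c2ccc(OC)cc2OC)[C@H]3c2cc(OC)cc(OC)c2)c(Cl)c1
F6 | step 11 | (2R)-5-chloro-7-methoxy-2-RS2-2,3-dihydro-4H-chromen-4-one | O=C1C[C@H](c2ccc(OC)c3c2O[C@H](c2ccc(OC)cc2OC)[C@H]3c2cc(OC)cc(OC)c2)Oc2cc(OC)cc(Cl)c21
F7 | step 6 | (2R,3R)-7-bromo-2-(2,4-dimethoxyphenyl)-3-(3,5-dimethoxyphenyl)-4-methoxy-2,3-dihydro-1-benzofuran | Brc1ccc(OC)c2c1O[C@@H](c1ccc(OC)cc1OC)[C@@H]2c1cc(OC)cc(OC)c1
F8 | step 6 | [(2R,3R)-2-(2,4-dimethoxyphenyl)-3-(3,5-dimethoxyphenyl)-4-methoxy-2,3-dihydro-1-benzofuran-7-yl]boronic acid | OB(O)c1ccc(OC)c2c1O[C@@H](c1ccc(OC)cc1OC)[C@@H]2c1cc(OC)cc(OC)c1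
F9 | step 6 | (2S)-5-chloro-2-[(2R,3R)-2-(2,4-dimethoxyphenyl)-3-(3,5-dimethoxyphenyl)-4-methoxy-2,3-dihydro-1-benzofuran-7-yl]-7-methoxy-2,3-dihydro-4H-chromen-4-one | O=C1C[C@@H](c2ccc(OC)c3c2O[C@@H](c2ccc(OC)cc2OC)[C@@H]3c2cc(OC)cc(OC)c2)Oc2cc(OC)cc(Cl)c21
F10 | step 5 | 3-bromo-2-[(2,4-dimethoxyphenyl)methoxy]-6-methoxybenzonitrile | N#Cc1c(OCc2ccc(OC)cc2OC)c(Br)ccc1OC
F11 | step 5 | {3-bromo-2-[(2,4-dimethoxyphenyl)methoxy]-6-methoxyphenyl}(3,5-dimethoxyphenyl)methanimine | N=C(c1cc(OC)cc(OC)c1)c1c(OCc2ccc(OC)cc2OC)c(Br)ccc1OC
F0 | step 15 | none | none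
F0 | step 17 | none | none
A1 | alternative 1 | (2S,3S)-4-bromo-3-(3,5-dimethoxyphenyl)-6-methoxy-2-RS2-2,3-dihydro-1-benzofuran | Brc1cc(OC)cc2c1[C@H](c1cc(OC)cc(OC)c1)[C@@H](c1ccc(OC)c3c1O[C@H](c1ccc(OC)cc1OC)[C@H]3c1cc(OC)cc(OC)c1)O2
A2 | alternative 1 | rac-3-bromo-2-[(3,5-dimethoxyphenyl)(4-methylbenzenesulfonyl)methyl]-5-methoxyphenol | Cc1ccc(cc1)S(=O)(=O)C(c1cc(OC)cc(OC)c1)c1c(O)cc(OC)cc1Br
A3 | alternative 1 | 1-(RS2-methyl)thiolan-1-ium bromide | [Br-].C1CC[S+](C1)Cc1ccc(OC)c2c1O[C@H](c1ccc(OC)cc1OC)[C@H]2c1cc(OC)cc(OC)c1
A4 | alternative 2 | (2S,3S)-7-bromo-2-(2,4-dimethoxyphenyl)-3-(3,5-dimethoxyphenyl)-4-methoxy-2,3-dihydro-1-benzofuran | Brc1ccc(OC)c2c1O[C@H](c1ccc(OC)cc1OC)[C@H]2c1cc(OC)cc(OC)c1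
A5 | alternative 2 | (2S,3S)-7-({3-chloro-2-[diazo(3,5-dimethoxyphenyl)methyl]-5-methoxyphenoxy}methyl)-2-(2,4-dimethoxyphenyl)-3-(3,5-dimethoxyphenyl)-4-methoxy-2,3-dihydro-1-benzofuran | [N-]=[N+]=C(c1cc(OC)cc(OC)c1)c1c(Cl)cc(OC)cc1OCc1ccc(OC)c2c1O[C@H](c1ccc(OC)cc1OC)[C@H]2c1cc(OC)cc(OC)c1
A6 | alternative 3 | (2S,3S)-2-(2,4-dimethoxyphenyl)-3-(3,5-dimethoxyphenyl)-7-iodo-4-methoxy-2,3-dihydro-1-benzofuran | Ic1ccc(OC)c2c1O[C@H](c1ccc(OC)cc1OC)[C@H]2c1cc(OC)cc(OC)c1
A7 | alternative 3 | (1S,2S)-1-(2,4-dimethoxyphenyl)-2-(3,5-dimethoxyphenyl)-2-(2-fluoro-6-methoxyphenyl)ethan-1-ol | O[C@H](c1ccc(OC)cc1OC)[C@@H](c1cc(OC)cc(OC)c1)c1c(F)cccc1OC
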